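## The problem

The target is a diester with no fused or bridged rings. A single cyclopentane (core atoms C1 with CH2O, C2 with CH3, C3 with O, C4 as CH2, C5 with CH(CH2OH)2) carries two identical (3S,4E)-4-formyl-3-(2-oxoethyl)hex-4-enoyl chains, one on the primary oxygen at C1 and one on the secondary oxygen at C3. The four ring stereocentres run C5–C1–C2–C3 with every vicinal pair trans, so once one is fixed absolutely each neighbour can be set by substrate control. The two chain stereocentres (C3′) are separated from the core by an ester and a methylene group; the core cannot direct them, so a reagent or catalyst must set them, twice and in the same sense. Each chain ends in a 1,5-dialdehyde, one aldehyde saturated and enolizable, the other an (E)-2-ethylidene enal. Together with two esters and a free 1,3-diol this rules out strong base, amines, hydride and oxidants late in the route, so all four aldehydes must appear in the last operation from a mask that opens in mild aqueous acid. The enabling feature is that the five carbons OHC–C4′–C3′–CH2–CHO are C2–C3–C4–C5–C6 of a pyridine without its nitrogen, the ethylidene is an acetyl group on C3 at the reduced level, and C3′ is pyridine C4. 3-Acetylpyridine therefore holds every chain carbon except C1′ and C2′, and the C2′–C3′ bond is the one formed when an acetate enolate equivalent adds to C4 of an activated pyridinium ion. Since both chains sit on acetate positions of the core, both can be built at once.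

## Retrosynthesis

**Unmasking (22 ⇒ 21 ⇒ 20).** Target 22 is traced to the bis(carbinol) 21, in which each chain is a 3-(1-hydroxyethyl)-1-methoxycarbonyl-1,4-dihydropyridine and the diol is an acetonide. Only heteroatom bonds are cut: per ring the two N–C(sp2) bonds and the carbinol C–O bond, plus the two acetal C–O bonds. Acetal protection of four aldehydes of two kinds would leave the ethylidene geometry to a separate olefination. The dihydropyridine hides both aldehydes of a chain, and the enal arises by a Stork–Danheiser-type transposition whose thermodynamic outcome is the E isomer. 21 comes from diketone 20 by 1,2-reduction, which need only spare esters and carbamates. The forward hydrolysis must go to completion at both rings under acid mild enough for the two esters.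

**Key disconnection (20 ⇒ 16 + 17 + 18).** In 20 the two C2′–C3′ bonds are cut, each between an acetate α-carbon and C4 of a dihydropyridine. This leads to the core bis(silyl ketene acetal) 16 and two equivalents each of 3-acetylpyridine 17 and methyl chloroformate 18, which combine to the pyridinium salt 19. The neighbouring cuts are esterification of the core with a finished chain acid (C1′–O) or stepwise growth of the chain from C3′. Against them, this cut makes two C–C bonds and two stereocentres in one operation, avoids acylating the hindered C3 oxygen with a valuable acid, and takes seven of nine chain carbons from a bulk heteroarene. Precursor 16 has no chain stereocentre and no aldehyde. The forward reaction must attack C4 rather than C2/C6 and show the same facial sense at two centres the core cannot influence, hence a chiral anion-binding thiourea.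

**Acetates (16 ⇒ 14 ⇒ 13).** 16 is the double O-silylation product of diacetate 14 (two Si–O bonds). In 14 the C3–O bond is cut with inversion: 14 is planned from diol 13, whose C3 hydroxyl is cis to the C2 methyl, by a double Mitsunobu acetylation. Small hydrides reduce 2,3-trans-disubstituted cyclopentanones with poor selectivity, whereas a bulky borohydride gives the 2,3-cis alcohol reliably. Since acetates are needed anyway, taking the C3 epimer and inverting it during acetylation costs no step. The demand is that SN2 displacement at a secondary cyclopentyl carbon outruns elimination.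

**Oxidation levels (13 ⇒ 12 ⇒ 11).** The C3–H bond of 13 is cut back to ketone 12, and the primary C–O bond of 12 to the C–Si bond of silane 11 (Tamao–Kumada oxidation). An alkoxysilane is chosen over an arylsilane because its oxidation is buffered and leaves the acetonide intact. Both steps are functional-group changes on an already complete carbon skeleton.

**Core substituents (11 ⇒ 7 + 8).** The C1–CH2 and C2–CH3 bonds of 11 are cut in one three-component step: copper-catalysed addition of the Grignard reagent 9 (from chlorosilane 8) to enone 7, then methylation of enolate 10. The single stereocentre of 7 (C5) relays to C1 and then to C2, so three ring centres come from one. The alternative of introducing CH2OH as an aldol with formaldehyde would leave a retro-aldol-prone β-hydroxy ketone. The enolate must be methylated before it equilibrates.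

**Chiral pool (7 ⇒ 6 ⇒ 5 ⇒ 4 ⇒ 1 + 2).** Enone 7 arises by allylic oxidation of alcohol 6, the acetonide of triol 5, which is the reduction product of malonate 4. The C5–CH bond of 4 is cut by Tsuji–Trost alkylation into the commercial monoacetate 1 and dimethyl malonate 2. The acetate-bearing carbon of 1 becomes C5 with retention, and the carbinol carbon is later sacrificed as the enone carbonyl. The malonate must be reduced and ketalized before the enone is made, since a free malonate C–H would quench the Grignard reagent.

## Roads not taken

**Alternative 1:** The cut is in the core: ring bond C1–C5 together with the C2–H bond, leading to the acyclic enal/alkylidene malonate A2. In the forward step a chiral imidazolidinone salt forms the iminium ion of A2, the dihydropyridine hydride donor A3 reduces it at C2, and the resulting enamine closes the five-membered ring by Michael addition (5-exo-trig) onto the alkylidene malonate, giving A1. It builds the ring and up to three core stereocentres in one organocatalytic operation, mirrors how iridoid cyclopentanes are made in nature, and leaves the formyl and malonate groups at oxidation levels one reduction away from the target. Its weak points are that A2 needs its own asymmetric synthesis of the silyloxy stereocentre and a trisubstituted enal, and that its γ-silyloxy group can be lost through the dienamine. Hydride delivery next to an existing stereocentre also raises a matched/mismatched question, and the C1/C5 relationship rests on the Michael transition state. Above all, it leaves both chains unsolved: they would have to be made enantioselectively elsewhere, in double quantity, and esterified onto a hindered secondary alcohol with masked aldehydes. For the core alone this road may be shorter and more elegant than the seven steps from 1 to 13. The chosen plan sets against it a core built only from substrate-controlled reactions with strong precedent, and it spends its one unprecedented step on the chains, the part that is duplicated.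

**Alternative 2:** The cut is again in the core: the C1–CH2 and C2–CH3 bonds, from enone A5 (the same compound as 7). The forward step is the CuI-catalysed (monovalent copper) addition of a silylmethyl Grignard reagent and methylation of the enolate, giving ketone A4 (the same compound as 11) with no ring closure. The reaction is reliable, sets two stereocentres by relay from C5 and brings the hydroxymethyl group in masked form. As a governing strategy it has the same gap as Alternative 1: the chains are not addressed and would have to arrive as a separately made, aldehyde-masked acid used in at least twofold amount. For the core this road is as good as the chosen one, and indeed the chosen route adopts it unchanged as step 5. What the chosen plan adds is the two-directional construction of both chains on the core from two acetates, at the cost of one step beyond known chemistry.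

**Alternative 3:** The cut is inside each chain: the C3′–CH2 bond of the oxoethyl arm and an acetal C–O bond, from enal A7 (as 1-oxadiene) and ethyl vinyl ether A8. The forward step is an endo inverse-demand hetero-Diels–Alder reaction on the chromium chloride complex CrCl(L) of a chiral tridentate Schiff base L (trivalent chromium), closing the dihydropyran A6. This reaction class is established with high enantioselectivity for β-alkyl enals, so C3′ would be set with direct precedent, and the dihydropyran stores the 1,5-dialdehyde as a stable acetal and enol ether. The weak points are the steps still needed after A6. The two-carbon ethylidene must be appended at C5 of the pyran with control of geometry and the silyloxyethyl arm oxidized to the acid. More than two equivalents of that acid must then be esterified onto the core, including the hindered C3 oxygen, before unmasking. On precedent for the stereodefining step and on convergence this road is better than the chosen one. The chosen plan sets against it a chain made in three operations from the diacetate, a building block (17) that already contains the ethylidene carbons, and no esterification with a precious acid.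

Key step: step 10

Remark on the chemistry: core atoms are numbered C1 (CH2O), C2 (CH3), C3 (O), C4 (CH2), C5 (CH(CH2OH)2 or dioxanyl) in the discussion; systematic names use their own locants.
Remark on the chemistry: the sense of induction of the thiourea in step 10 cannot be predicted; it is assumed that one enantiomer delivers 4R at both dihydropyridines, and that enantiomer is the one used (the R,R,S form is written).

Step 1
Reactants: 1 (1S,4R)-cis-4-acetoxycyclopent-2-en-1-ol; 2 dimethyl malonate
Product: 4 dimethyl 2-[(1R,4S)-4-hydroxycyclopent-2-en-1-yl]propanedioate, via sodium dimethyl malonate 3 (not isolated)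
Conditions: 2 (2.0 equiv), NaH (1.9 equiv), THF, 0 °C; then 1, Pd(PPh3)4 (3 mol %, zerovalent palladium), THF, rt → 50 °C
Reagents that add atoms: none
Why: Tsuji–Trost allylic alkylation; palladium ionizes the acetate anti and the malonate attacks the π-allyl anti to the metal at the terminus remote from the hydroxyl, so the C–C bond forms with net retention and fixes the future C5 (cis-1,4 product).

Step 2
Reactants: 4 dimethyl 2-[(1R,4S)-4-hydroxycyclopent-2-en-1-yl]propanedioate
Product: 5 2-[(1R,4S)-4-hydroxycyclopent-2-en-1-yl]propane-1,3-diol
Conditions: LiAlH4 (3 equiv), THF, 0 °C → reflux; aq. NaOH work-up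
Reagents that add atoms: none
Why: Hydride reduction of both esters to the 1,3-diol; the isolated alkene and the allylic alkoxide are inert and no stereocentre is touched.

Step 3
Reactants: 5 2-[(1R,4S)-4-hydroxycyclopent-2-en-1-yl]propane-1,3-diol
Product: 6 (1S,4R)-4-(2,2-dimethyl-1,3-dioxan-5-yl)cyclopent-2-en-1-ol
Conditions: 2,2-dimethoxypropane, pyridinium p-toluenesulfonate (10 mol %), acetone, rt; then brief MeOH/H2O, NaHCO3
Reagents that add atoms: 2,2-dimethoxypropane COC(C)(C)OC
Why: Acid-catalysed acetal exchange gives the six-membered 1,3-dioxane; the secondary hydroxyl cannot form a ring and any mixed ketal there is cleaved in the work-up.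

Step 4
Reactants: 6 (1S,4R)-4-(2,2-dimethyl-1,3-dioxan-5-yl)cyclopent-2-en-1-ol
Product: 7 (4R)-4-(2,2-dimethyl-1,3-dioxan-5-yl)cyclopent-2-en-1-one
Conditions: activated MnO2 (15 equiv), CH2Cl2, rt
Reagents that add atoms: none
Why: Allylic alcohol oxidation under neutral heterogeneous conditions, which leaves the γ-stereocentre and the acetonide untouched.

Step 5
Reactants: 7 (4R)-4-(2,2-dimethyl-1,3-dioxan-5-yl)cyclopent-2-en-1-one; 8 (chloromethyl)dimethyl(propan-2-yloxy)silane
Product: 11 (2R,3S,4S)-4-(2,2-dimethyl-1,3-dioxan-5-yl)-3-{[dimethyl(propan-2-yloxy)silyl]methyl}-2-methylcyclopentan-1-one, via {[dimethyl(propan-2-yloxy)silyl]methyl}magnesium chloride 9 (not isolated), via chloromagnesium enolate of the conjugate adduct 10 (not isolated)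
Conditions: 8, Mg, THF, rt; then CuI (10 mol %), 7, THF, −78 → −40 °C; then MeI (5 equiv), DMPU, −40 → 0 °C
Reagents that add atoms: iodomethane CI
Why: Copper-catalysed conjugate addition followed by enolate alkylation (three-component coupling); the nucleophile adds to C1 anti to the C5 dioxanyl group and methyl iodide then attacks C2 anti to the new C1 substituent, giving the 1,2-trans, 1,5-trans ketone, which is also the thermodynamic isomer.

Step 6
Reactants: 11 (2R,3S,4S)-4-(2,2-dimethyl-1,3-dioxan-5-yl)-3-{[dimethyl(propan-2-yloxy)silyl]methyl}-2-methylcyclopentan-1-one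
Product: 12 (2R,3S,4R)-4-(2,2-dimethyl-1,3-dioxan-5-yl)-3-(hydroxymethyl)-2-methylcyclopentan-1-one
Conditions: 30% H2O2, KF, KHCO3, THF/MeOH (1:1), rt → 40 °C
Reagents that add atoms: hydrogen peroxide OO
Why: Tamao–Kumada oxidation of the alkoxysilane C–Si bond to C–OH under buffered conditions that spare the ketone and the acetonide; any epimerization at C2 returns to the favoured all-trans ketone.

Step 7
Reactants: 12 (2R,3S,4R)-4-(2,2-dimethyl-1,3-dioxan-5-yl)-3-(hydroxymethyl)-2-methylcyclopentan-1-one
Product: 13 (1S,2R,3S,4R)-4-(2,2-dimethyl-1,3-dioxan-5-yl)-3-(hydroxymethyl)-2-methylcyclopentan-1-ol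
Conditions: LiBH(sec-Bu)3 (2.5 equiv), THF, −78 °C; then aq. NaOH, 30% H2O2, 0 °C
Reagents that add atoms: none
Why: Bulky trialkylborohydride reduction; hydride enters the cyclopentanone from the face opposite the adjacent C2 methyl (and the C5 dioxanyl), giving the C3 hydroxyl cis to the methyl, which is deliberately the epimer that step 8 inverts.

Step 8
Reactants: 13 (1S,2R,3S,4R)-4-(2,2-dimethyl-1,3-dioxan-5-yl)-3-(hydroxymethyl)-2-methylcyclopentan-1-ol
Product: 14 (1R,2R,3S,4R)-3-(acetoxymethyl)-4-(2,2-dimethyl-1,3-dioxan-5-yl)-2-methylcyclopentyl acetate
Conditions: AcOH (3 equiv), PPh3 (3 equiv), diisopropyl azodicarboxylate (3 equiv), toluene/THF, 0 °C → rt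
Reagents that add atoms: acetic acid CC(=O)O
Why: Double Mitsunobu esterification; the primary alcohol is acetylated and the secondary alkoxyphosphonium ion at C3 is displaced by acetate with SN2 inversion, which sets C3 trans to the C2 methyl and cis to the C1 acetoxymethyl group.

Step 9
Reactants: 14 (1R,2R,3S,4R)-3-(acetoxymethyl)-4-(2,2-dimethyl-1,3-dioxan-5-yl)-2-methylcyclopentyl acetate
Product: 16 bis(tert-butyldimethylsilyl ketene acetal) of diacetate 14, via dilithium bis(enolate) of the diacetate 15 (not isolated)
Conditions: LiN(iPr)2 (2.4 equiv, commercial solution), THF, −78 °C; then TBSCl (2.6 equiv), DMPU/THF, −78 °C → rt; pentane, filtration, used crude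
Reagents that add atoms: tert-butyldimethylsilyl chloride CC(C)(C)[Si](C)(C)Cl
Why: Kinetic deprotonation of both acetates and O-silylation of the lithium enolates in the presence of a dipolar cosolvent, the standard access to acetate-derived silyl ketene acetals; non-aqueous isolation avoids hydrolysis.

Step 10
Reactants: 16 bis(tert-butyldimethylsilyl ketene acetal) of diacetate 14; 17 3-acetylpyridine; 18 methyl chloroformate
Product: 20 core acetonide bis{2-[(4R)-3-acetyl-1-(methoxycarbonyl)-1,4-dihydropyridin-4-yl]acetate}, via 3-acetyl-1-(methoxycarbonyl)pyridinium chloride 19 (not isolated)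
Conditions: 17 (2.6 equiv), 18 (2.6 equiv), Et2O, 0 °C → rt; then 1-[(1R,2R)-2-(2-methyl-5-phenylpyrrol-1-yl)cyclohexyl]-3-[(2S)-1-(diisobutylamino)-3,3-dimethyl-1-oxobutan-2-yl]thiourea (20 mol %), 16 (slow addition), Et2O, −78 → −60 °C; aq. NaHCO3
Reagents that add atoms: none
Why: Proposed new method: 17 and 18 give the N-acylpyridinium chloride 19, the thiourea binds its chloride to form a chiral contact ion pair soluble in ether, and each ketene acetal carbon of 16 adds to C4 of one cation, after which chloride removes the silyl group and frees the catalyst. The closest known reaction types are the uncatalysed C4 addition of silyl ketene acetals to N-alkoxycarbonyl-3-acylpyridinium salts and the thiourea anion-binding acyl-Mannich addition of acetate-derived silyl ketene acetals to N-acylisoquinolinium and N-acylpyridinium chlorides; a C4-selective, catalyst-controlled addition carried out twice on one nucleophile has not been shown. No ring is closed; the two C2′–C3′ bonds form and two pyridines are dearomatized. Both new stereocentres (C4 of each dihydropyridine, R) are set by the catalyst alone, since the nearest core stereocentres lie four and five bonds away across an ester. Attack at C4 instead of C2 or C6 is secured by the 3-acetyl group, which makes C4 the vinylogous acceptor position and leaves a push–pull N–C2=C3–C=O product, and by the soft, bulky silyl ketene acetal. The step also needs a slow racemic background reaction, which the low temperature and the poor solubility of uncomplexed 19 in ether should provide. As the two additions are independent, any leakage appears as diastereomers of 20 that can be removed, not as loss of enantiomeric purity.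

Step 11
Reactants: 20 core acetonide bis{2-[(4R)-3-acetyl-1-(methoxycarbonyl)-1,4-dihydropyridin-4-yl]acetate}
Product: 21 core acetonide bis{2-[(4R)-3-(1-hydroxyethyl)-1-(methoxycarbonyl)-1,4-dihydropyridin-4-yl]acetate}
Conditions: NaBH4 (3 equiv), CeCl3·7H2O (2.2 equiv), MeOH/THF, −40 °C; acetone quench, aq. NaHCO3; used crude
Reagents that add atoms: none
Why: Luche 1,2-reduction of the two β-(acylamino)enone carbonyls; esters and carbamates are inert at this temperature, and the new carbinol centres are formed as mixtures that are erased in step 12 (a methanol-trapped form would converge to the same cation).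

Step 12
Reactants: 21 core acetonide bis{2-[(4R)-3-(1-hydroxyethyl)-1-(methoxycarbonyl)-1,4-dihydropyridin-4-yl]acetate}
Product: 22 [(1S,2R,3R,5R)-5-(1,3-dihydroxypropan-2-yl)-2-methyl-3-{[(3S,4E)-4-formyl-3-(2-oxoethyl)hex-4-enoyl]oxy}cyclopentyl]methyl (3S,4E)-4-formyl-3-(2-oxoethyl)hex-4-enoate (CNP0313563.1)
Conditions: 1 M aq. HCl/THF (1:4), 0 °C → rt; EtOAc extraction, aqueous washes
Reagents that add atoms: water O
Why: Stork–Danheiser-type carbonyl transposition of a vinylogous carbamate: acid ionizes each carbinol through the N-acyl enamine to a 3-ethylidene N-acyliminium ion, water adds at C2 and the hemiaminal opens to the enal, then hydrolysis of the remaining ene-carbamate releases the saturated aldehyde and methyl carbamate while the acetonide is hydrolysed in the same medium. The E enal is the thermodynamic isomer reached through reversible ionization, and C3′ is not α to any carbonyl, so it is not epimerized.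

## Compound list

1 | (1S,4R)-cis-4-acetoxycyclopent-2-en-1-ol | C1=C[C@@H](O)C[C@H]1OC(C)=O | starting material
2 | dimethyl malonate | COC(=O)CC(=O)OC | starting material
3 | sodium dimethyl malonate | [Na+].COC(=O)[CH-]C(=O)OC | intermediate
4 | dimethyl 2-[(1R,4S)-4-hydroxycyclopent-2-en-1-yl]propanedioate (1,4-cis) | C1=C[C@@H](O)C[C@H]1C(C(=O)OC)C(=O)OC | intermediate
5 | 2-[(1R,4S)-4-hydroxycyclopent-2-en-1-yl]propane-1,3-diol | C1=C[C@@H](O)C[C@H]1C(CO)CO | intermediate
6 | (1S,4R)-4-(2,2-dimethyl-1,3-dioxan-5-yl)cyclopent-2-en-1-ol | C1=C[C@@H](O)C[C@H]1C2COC(C)(C)OC2 | intermediate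
7 | (4R)-4-(2,2-dimethyl-1,3-dioxan-5-yl)cyclopent-2-en-1-one | C1=CC(=O)C[C@H]1C2COC(C)(C)OC2 | intermediate
8 | (chloromethyl)dimethyl(propan-2-yloxy)silane | CC(C)O[Si](C)(C)CCl | starting material
9 | {[dimethyl(propan-2-yloxy)silyl]methyl}magnesium chloride | CC(C)O[Si](C)(C)C[Mg]Cl | intermediate
10 | chloromagnesium enolate of the conjugate adduct (silylmethyl group anti to dioxanyl) | CC(C)O[Si](C)(C)C[C@@H]1C=C(O[Mg]Cl)C[C@H]1C2COC(C)(C)OC2 | intermediate
11 | (2R,3S,4S)-4-(2,2-dimethyl-1,3-dioxan-5-yl)-3-{[dimethyl(propan-2-yloxy)silyl]methyl}-2-methylcyclopentan-1-one (2,3-trans; 3,4-trans) | CC(C)O[Si](C)(C)C[C@@H]1[C@@H](C)C(=O)C[C@H]1C2COC(C)(C)OC2 | intermediate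
12 | (2R,3S,4R)-4-(2,2-dimethyl-1,3-dioxan-5-yl)-3-(hydroxymethyl)-2-methylcyclopentan-1-one | OC[C@@H]1[C@@H](C)C(=O)C[C@H]1C2COC(C)(C)OC2 | intermediate
13 | (1S,2R,3S,4R)-4-(2,2-dimethyl-1,3-dioxan-5-yl)-3-(hydroxymethyl)-2-methylcyclopentan-1-ol (ring OH cis to CH3) | OC[C@@H]1[C@@H](C)[C@@H](O)C[C@H]1C2COC(C)(C)OC2 | intermediate
14 | (1R,2R,3S,4R)-3-(acetoxymethyl)-4-(2,2-dimethyl-1,3-dioxan-5-yl)-2-methylcyclopentyl acetate (all vicinal pairs trans) | CC(=O)OC[C@@H]1[C@@H](C)[C@H](OC(C)=O)C[C@H]1C2COC(C)(C)OC2 | intermediate
15 | dilithium bis(enolate) of diacetate 14 | [Li]OC(=C)OC[C@@H]1[C@@H](C)[C@H](OC(=C)O[Li])C[C@H]1C2COC(C)(C)OC2 | intermediate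
16 | bis(tert-butyldimethylsilyl ketene acetal) of diacetate 14 (each acetate as CH2=C(OTBS)O–) | C=C(O[Si](C)(C)C(C)(C)C)OC[C@@H]1[C@@H](C)[C@H](OC(=C)O[Si](C)(C)C(C)(C)C)C[C@H]1C2COC(C)(C)OC2 | intermediate
17 | 3-acetylpyridine | CC(=O)c1cccnc1 | starting material
18 | methyl chloroformate | COC(=O)Cl | starting material
19 | 3-acetyl-1-(methoxycarbonyl)pyridinium chloride | CC(=O)c1ccc[n+](C(=O)OC)c1.[Cl-] | intermediate
20 | core acetonide bis{2-[(4R)-3-acetyl-1-(methoxycarbonyl)-1,4-dihydropyridin-4-yl]acetate} | CC(=O)C1=CN(C(=O)OC)C=C[C@H]1CC(=O)OC[C@@H]2[C@@H](C)[C@H](OC(=O)C[C@@H]3C=CN(C(=O)OC)C=C3C(C)=O)C[C@H]2C4COC(C)(C)OC4 | intermediate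
21 | core acetonide bis{2-[(4R)-3-(1-hydroxyethyl)-1-(methoxycarbonyl)-1,4-dihydropyridin-4-yl]acetate} (carbinol epimers) | CC(O)C1=CN(C(=O)OC)C=C[C@H]1CC(=O)OC[C@@H]2[C@@H](C)[C@H](OC(=O)C[C@@H]3C=CN(C(=O)OC)C=C3C(C)O)C[C@H]2C4COC(C)(C)OC4 | intermediate
22 | [(1S,2R,3R,5R)-5-(1,3-dihydroxypropan-2-yl)-2-methyl-3-{[(3S,4E)-4-formyl-3-(2-oxoethyl)hex-4-enoyl]oxy}cyclopentyl]methyl (3S,4E)-4-formyl-3-(2-oxoethyl)hex-4-enoate | C/C=C(/C=O)[C@@H](CC=O)CC(=O)OC[C@@H]1[C@@H](C)[C@H](OC(=O)C[C@H](CC=O)/C(C=O)=C\C)C[C@H]1C(CO)CO | target

## Step count and risks

Total step count: 12. Longest linear sequence: 12 steps (1 → 22); compounds 2, 8, 17 and 18 are commercial and enter directly.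

**Step 10 (key step).** The most likely failure is poor facial selectivity at one or both C4 centres. The 3-acetylpyridinium ion is electrophilic enough to react with the ketene acetal without the catalyst, and no thiourea has been tuned to C4 of a pyridinium ion. Competing C6 attack and an incomplete second addition would add to the loss. The fallback uses known chemistry, with auxiliary instead of catalyst control; it sets out from 16 and returns at 20. Nicotinoyl chloride is coupled with (S)-4-benzyl-1,3-thiazolidine-2-thione to (4S)-(4-benzyl-2-thioxo-1,3-thiazolidin-3-yl)(pyridin-3-yl)methanone F1. N-Methoxycarbonylpyridinium salts of such nicotinoyl auxiliaries are known to accept silyl ketene acetals at C4 on the face left open by the folded auxiliary. 16, F1 and 18 should therefore give the bis(auxiliary amide) adduct F2 (the auxiliary enantiomer is chosen for 4R; the S form is written). The activated amides are exchanged with N,O-dimethylhydroxylamine to the bis(N-methoxy-N-methylamide) F3, and MeMgBr at −78 → −20 °C converts both Weinreb amides into the methyl ketones of 20 while the alkyl esters are spared.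

**Step 12.** The most likely failures are incomplete hydrolysis (stalling at cyclic N-acyl hemiaminals), geometric scrambling of the enals, and oligomeric acetal formation between the freed diol and the aldehydes, because three different unmaskings are asked of one medium. The fallback runs from 21 to 22 and separates the events. Catalytic p-toluenesulfonic acid in wet acetone should effect the transposition and ene-carbamate hydrolysis while the solvent keeps the diol ketalized, giving the acetonide tetraaldehyde F4. This can be purified and, if needed, equilibrated to the E,E isomer. The acetonide is then removed last with 80% aqueous acetic acid at room temperature.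

**Step 8.** The most likely failure is elimination to the cyclopentene, or retention through an acyloxyphosphonium pathway, at the hindered secondary centre, because acetic acid is a weak Mitsunobu acid. The fallback sets out from 13 and returns at 14. Selective acetylation of the primary hydroxyl (acetyl chloride, 2,4,6-collidine, −78 °C) gives the monoacetate F5, and mesylation gives the mesylate F6. Displacement with CsOAc and 18-crown-6 in toluene at 80 °C, an SN2 inversion, then gives 14.

**Step 5.** The most likely failure is proton transfer between product ketone and the magnesium enolate during the slow methylation, which would give unmethylated, C4-methylated and dimethylated material. The fallback sets out from 7 and returns at 11, placing the methyl group before the conjugate addition. α-Iodination (I2, pyridine) gives the 2-iodoenone F7. Stille methylation (Me4Sn, Pd2(dba)3 (zerovalent palladium), AsPh3, CuI, NMP) gives the 2-methylenone F8. CuI-catalysed addition of 9 then sets C1 anti to C5; protonation gives in part the 1,2-cis ketone F9, which DBU equilibrates to the all-trans ketone 11.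

## Further compounds

F1 | step 10 | (4S)-(4-benzyl-2-thioxo-1,3-thiazolidin-3-yl)(pyridin-3-yl)methanone | O=C(c1cccnc1)N2C(=S)SC[C@@H]2Cc3ccccc3
F2 | step 10 | core acetonide bis{2-[(4R)-3-{[(4S)-4-benzyl-2-thioxo-1,3-thiazolidin-3-yl]carbonyl}-1-(methoxycarbonyl)-1,4-dihydropyridin-4-yl]acetate} | O=C(N5C(=S)SC[C@@H]5Cc6ccccc6)C1=CN(C(=O)OC)C=C[C@H]1CC(=O)OC[C@@H]2[C@@H](C)[C@H](OC(=O)C[C@@H]3C=CN(C(=O)OC)C=C3C(=O)N7C(=S)SC[C@@H]7Cc8ccccc8)C[C@H]2C4COC(C)(C)OC4
F3 | step 10 | core acetonide bis{2-[(4R)-3-[methoxy(methyl)carbamoyl]-1-(methoxycarbonyl)-1,4-dihydropyridin-4-yl]acetate} | CON(C)C(=O)C1=CN(C(=O)OC)C=C[C@H]1CC(=O)OC[C@@H]2[C@@H](C)[C@H](OC(=O)C[C@@H]3C=CN(C(=O)OC)C=C3C(=O)N(C)OC)C[C@H]2C4COC(C)(C)OC4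
F4 | step 12 | acetonide of target 22: [(1S,2R,3R,5R)-5-(2,2-dimethyl-1,3-dioxan-5-yl)-2-methyl-3-{[(3S,4E)-4-formyl-3-(2-oxoethyl)hex-4-enoyl]oxy}cyclopentyl]methyl (3S,4E)-4-formyl-3-(2-oxoethyl)hex-4-enoate | C/C=C(/C=O)[C@@H](CC=O)CC(=O)OC[C@@H]1[C@@H](C)[C@H](OC(=O)C[C@H](CC=O)/C(C=O)=C\C)C[C@H]1C2COC(C)(C)OC2
F5 | step 8 | [(1S,2R,3S,5R)-5-(2,2-dimethyl-1,3-dioxan-5-yl)-3-hydroxy-2-methylcyclopentyl]methyl acetate | CC(=O)OC[C@@H]1[C@@H](C)[C@@H](O)C[C@H]1C2COC(C)(C)OC2
F6 | step 8 | [(1S,2R,3S,5R)-5-(2,2-dimethyl-1,3-dioxan-5-yl)-2-methyl-3-(methylsulfonyloxy)cyclopentyl]methyl acetate | CC(=O)OC[C@@H]1[C@@H](C)[C@@H](OS(C)(=O)=O)C[C@H]1C2COC(C)(C)OC2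
F7 | step 5 | (4S)-4-(2,2-dimethyl-1,3-dioxan-5-yl)-2-iodocyclopent-2-en-1-one | C1=C(I)C(=O)C[C@H]1C2COC(C)(C)OC2
F8 | step 5 | (4R)-4-(2,2-dimethyl-1,3-dioxan-5-yl)-2-methylcyclopent-2-en-1-one | C1=C(C)C(=O)C[C@H]1C2COC(C)(C)OC2
F9 | step 5 | (2S,3S,4S)-4-(2,2-dimethyl-1,3-dioxan-5-yl)-3-{[dimethyl(propan-2-yloxy)silyl]methyl}-2-methylcyclopentan-1-one (C2 epimer of 11) | CC(C)O[Si](C)(C)C[C@@H]1[C@H](C)C(=O)C[C@H]1C2COC(C)(C)OC2
A1 | alternative 1 | dimethyl 2-[2-formyl-3-methyl-4-(tert-butyldimethylsilyloxy)cyclopentyl]propanedioate, all vicinal pairs trans | O=C[C@@H]1[C@@H](C)[C@H](O[Si](C)(C)C(C)(C)C)C[C@H]1C(C(=O)OC)C(=O)OC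
A2 | alternative 1 | dimethyl 2-[(3R,4E)-3-(tert-butyldimethylsilyloxy)-4-methyl-6-oxohex-4-en-1-ylidene]propanedioate | O=C/C=C(C)/[C@H](O[Si](C)(C)C(C)(C)C)CC=C(C(=O)OC)C(=O)OC
A3 | alternative 1 | diethyl 2,6-dimethyl-1,4-dihydropyridine-3,5-dicarboxylate (Hantzsch ester) | CCOC(=O)C1=C(C)NC(C)=C(C1)C(=O)OCC
A4 | alternative 2 | (2R,3S,4S)-4-(2,2-dimethyl-1,3-dioxan-5-yl)-3-{[dimethyl(propan-2-yloxy)silyl]methyl}-2-methylcyclopentan-1-one (identical with 11) | CC(C)O[Si](C)(C)C[C@@H]1[C@@H](C)C(=O)C[C@H]1C2COC(C)(C)OC2
A5 | alternative 2 | (4R)-4-(2,2-dimethyl-1,3-dioxan-5-yl)cyclopent-2-en-1-one (identical with 7) | C1=CC(=O)C[C@H]1C2COC(C)(C)OC2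
A6 | alternative 3 | cis-2-ethoxy-4-[2-(tert-butyldimethylsilyloxy)ethyl]-3,4-dihydro-2H-pyran | CC(C)(C)[Si](C)(C)OCC[C@@H]1C[C@H](OCC)OC=C1
A7 | alternative 3 | (E)-5-(tert-butyldimethylsilyloxy)pent-2-enal | CC(C)(C)[Si](C)(C)OCC/C=C/C=O
A8 | alternative 3 | ethyl vinyl ether | C=COCC
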